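**Analysis of the target**

Sideroxylonal A (19) is a 2-arylchroman. In chroman numbering (O1, C2, C3, C4, C4a to C8a) ring A is fused at C4a/C8a and carries hydroxyl groups on C5 and C7 and formyl groups on C6 and C8; ring B on C2 is a 2,4,6-trihydroxy-3,5-diformylphenyl group, so both arenes are hexasubstituted diformylphloroglucinol units. The pyran ring holds three contiguous stereocentres, C2 (R, ring B), C3 (R, isopropyl) and C4 (S, isobutyl): isopropyl and isobutyl are cis, and ring B is trans to isopropyl. In the half-chair that keeps the C4 isobutyl group pseudoaxial, away from the C5 oxygen, isopropyl and ring B are both equatorial, whereas the C2 epimer would force ring B and isobutyl into a 1,3-diaxial contact; C2 therefore has the configuration that equilibration should favour once C3 and C4 are cis, and it can be equilibrated because O1–C2 is a benzylic ether bond next to an oxygen-rich arene. The sensitive groups are the four aldehydes, the five acidic and easily oxidized phenols, and this same O1–C2 bond, which ionizes under acid or opens to a quinone methide. The synthesis is hard because two branched alkyl groups must stand cis on adjacent carbons that bear no functional handle, between two fully substituted arenes, and because four formyl groups have to be introduced. The strategy rests on one feature of ring A: C8a carries O1 and its neighbour C4a carries C4, with an oxygen on C5 next to C4a. This is the pattern left when a 3-alkoxyaryne takes up first the oxygen and then the carbon of a carbonyl group, and the rest of the pyran ring (C4, C3, C2 with isobutyl, isopropyl and ring B) is then the carbon chain of an enone.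

**Retrosynthetic reasoning**

19 to 18. The five O–CH3 bonds are cut first. Methyl ethers are the one phenol protection that should survive an aryne, a cationic iridium hydride, protic acid and a titanium Lewis acid. In 18 every methoxy group lies ortho to a formyl group, so chelation-assisted Lewis-acid cleavage should remove all five in one operation. The forward step must do this without opening O1–C2; the two formyl groups on ring B deactivate that bond.

18 to 17. The four aryl–CHO bonds are cut next. C6, C8, C3' and C5' are the only unsubstituted aromatic positions, and each lies between two oxygen substituents, so exhaustive electrophilic formylation has no regiochemical choice to make. Doing it late keeps aldehydes out of the aryne step and the hydrogenation. The forward reaction has to overcome the deactivation that each new formyl group brings.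

17 to 16. Here only the configuration at C2 changes: O1–C2 is broken and re-formed. Because 17 is the more stable epimer, C2 need not be controlled when the ring is first made; reversible ionization to the ring B benzylic cation should deliver it. The forward step must equilibrate C2 without touching C3 and C4.

16 to 15. The C3–H and C4–H bonds are cut, which leads back to the C3=C4 alkene of 15. Syn addition of hydrogen makes isopropyl and isobutyl cis, so one reaction sets both centres in their relative sense. C2 of 15 is stereogenic and racemic, and its aryl group shields one face of the alkene; a chiral catalyst is therefore expected to reduce one enantiomer of 15 much faster than the other. The hydrogenation is planned as a kinetic resolution that fixes the absolute configuration of C3 and C4.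

15 to 6 and 11. This is the key disconnection: C8a–O1, C4a–C4 and O1–C2 are cut together. Backwards, 15 opens at O1–C2 to the ortho-quinone methide 14, 14 closes to the benzoxete 13, and 13 divides into aryne 12 and the carbonyl group of 11. Cutting here removes the whole pyran ring and leaves two pieces of very different polarity, each a few steps from commercial material. No other set of three bonds separates ring A from the C2–C3–C4 chain while placing both branches and ring B in one simple partner. The forward reaction must engage the C=O bond of an enolizable ketone and must deliver oxygen to C8a and carbon to C4a.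

11 to 10 to 7 and 8. The C=C bond of 11 (C2=C3 in chroman numbering) comes from dehydration of 10, and the C–C bond of 10 from an aldol addition of 7 to 8. Ketone 7 is symmetrical and already contains C3, C4, the isopropyl group and the isobutyl group; aldehyde 8 is ring B with C2.

6 to 3 to 2 to 1. The aryne precursor needs silicon and triflate on neighbouring carbons, with silicon next to a methoxy group. The C–Si bond comes from a 1,3-shift of silicon from oxygen to carbon (4 to 5) after halogen–metal exchange on 3. The bromine of 2 marks the position between hydroxyl and methoxy of phenol 1, which is the future C4a.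

**Alternatives that were turned down**

Alternative 1: The disconnection cuts C4–C4a and C3–C4 in an open chain. The forward key step is a one-pot double homologation of the ring A boronic ester A1: first with the lithiated form of carbamate A2 (building C4 with its isobutyl group), then with the lithiated form of the hindered benzoate A3 (building C3 with its isopropyl group). It gives the secondary boronic ester A4, in which boron stands on C3 where C2 will later be. In its favour, both C3 and C4 are set by reagent control in absolute and relative sense; on this point it is stronger than the chosen route, which gives up about half of its material in a kinetic resolution. Against it, A1 is an electron-rich aryl boronic ester with two ortho methoxy groups, so ate-complex formation is hindered and protodeboronation is likely. The second homologation must join a benzylic secondary boronic ester to an α-branched carbenoid, a combination in which ate formation tends to reverse and migration is slow. A4 contains no ring: C2 with ring B, the unmasking of one ring A oxygen, the closure of O1–C2 and the configuration of C2 are all still to come, at the cost of at least four or five further steps. The chosen strategy offers in its place three skeletal bonds and the pyran ring in a single step, with the chroman reached two steps later.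

Alternative 2: The disconnection goes through ring A itself, at C4a–C8a and C5–C6. In the forward key step the pyrone diene of precursor A5 adds on heating to its tethered silyl ynol ether, and the bridged adduct aromatizes by extrusion of the lactone bridge, giving the chroman A6 with ring A and the pyran ring closed together. In its favour, ring A is born fully substituted with both carbon substituents already in place at the carboxyl level, and the tether fixes the regiochemistry; on regiocontrol and on avoiding a late fourfold formylation it is stronger than the chosen route. Against it, A5 must already contain all three stereocentres in an open chain, together with a labile 6-alkoxypyrone on a secondary benzylic oxygen and a moisture-sensitive ynol ether. After the key step, four esters must each be adjusted to aldehydes and two kinds of protecting group removed, so the step count is a multiple of the present one. The chosen strategy uses the symmetry of the phloroglucinol rings instead: all open positions are equivalent sites between two oxygens, so the regiocontrol that A5 provides is not needed.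

Alternative 3: The disconnection is O1–C2 alone. In the forward key step a flavin-dependent oxidase of the family that dehydrogenates para-alkylphenols oxidizes the C2 methylene of the hexahydroxy 1,3-diarylpropane A7 to a ring B quinone methide, which a ring A hydroxyl captures to give the pentahydroxy chroman A8. In its favour, it needs no protecting groups, runs in water under mild conditions, and may set C2 at the ring closure; on mildness and atom economy it is stronger than the chosen route. Against it, the known substrates of these enzymes are simple para-alkylphenols, while A7 has a methylene flanked by two ortho hydroxyls and a branched chain carrying a second bulky arene, so enzyme engineering would be needed. A7 still contains the whole C3/C4 problem, the free phloroglucinols are air-sensitive, and only one bond is formed. The chosen strategy reaches the pentamethyl ether of A8 (compound 17) by chemical steps alone and builds ring A onto the chain in the same step that closes the pyran.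

Key step: step 6

Assumption: which enantiomer of the oxazoline ligand reduces the (S)-enantiomer of 15 faster is to be settled by a test reduction; the ligand is written as (S), and its mirror image is used if the test shows the opposite sense.

**Route**

Step 1
Reactants: 1 3,5-dimethoxyphenol
Product: 2 2-bromo-3,5-dimethoxyphenol
Conditions: NBS (1.0 equiv), i-Pr2NH (10 mol %), CH2Cl2, −78 °C to 0 °C
Reagents that add atoms: N-bromosuccinimide, O=C1CCC(=O)N1Br
Why: Electrophilic aromatic bromination; the amine relays bromine as an N-bromoamine hydrogen-bonded to the phenol and so steers it ortho to OH (C2, also para to the C5 methoxy group), while low temperature and exact stoichiometry hold back the 4-bromo isomer and the dibromide, which are removed by chromatography.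

Step 2
Reactants: 2 2-bromo-3,5-dimethoxyphenol
Product: 3 (2-bromo-3,5-dimethoxyphenoxy)trimethylsilane
Conditions: (Me3Si)2NH (0.6 equiv), THF, 70 °C; evaporation
Reagents that add atoms: hexamethyldisilazane, C[Si](C)(C)N[Si](C)(C)C
Why: O-silylation of a phenol with hexamethyldisilazane; the only other product is volatile, so the moisture-sensitive silyl ether is used crude.

Step 3
Reactants: 3 (2-bromo-3,5-dimethoxyphenoxy)trimethylsilane
Product: 6 3,5-dimethoxy-2-(trimethylsilyl)phenyl trifluoromethanesulfonate, via aryllithium 4 (not isolated), via lithium phenoxide 5 (not isolated)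
Conditions: n-BuLi (1.05 equiv), THF, −100 °C to −78 °C; then Tf2O (1.1 equiv), −100 °C to −78 °C
Reagents that add atoms: trifluoromethanesulfonic anhydride, O=S(=O)(OS(=O)(=O)C(F)(F)F)C(F)(F)F
Why: Bromine–lithium exchange gives aryllithium 4, whose carbanion takes the silyl group from the neighbouring oxygen (retro-Brook 1,3-shift, driven by formation of the phenoxide 5), and 5 is O-triflated in the same flask; this is the established way to ortho-silyl aryl triflates from ortho-bromophenols.

Step 4
Reactants: 7 2,6-dimethylheptan-4-one; 8 2,4,6-trimethoxybenzaldehyde
Product: 10 1-hydroxy-2-isopropyl-5-methyl-1-(2,4,6-trimethoxyphenyl)hexan-3-one (racemic mixture of diastereomers), via lithium enolate 9 (not isolated)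
Conditions: LiN(i-Pr)2 (1.1 equiv), THF, −78 °C; then 8, −78 °C; aq NH4Cl at −78 °C
Reagents that add atoms: none
Why: Directed aldol addition: the symmetrical ketone gives a single enolate 9, the aldehyde has no α-hydrogen, and the cold quench forestalls retro-aldol cleavage; both new stereocentres disappear in step 5, so their ratio is of no concern.

Step 5
Reactants: 10 1-hydroxy-2-isopropyl-5-methyl-1-(2,4,6-trimethoxyphenyl)hexan-3-one
Product: 11 (E)-2-isopropyl-5-methyl-1-(2,4,6-trimethoxyphenyl)hex-1-en-3-one
Conditions: TsOH·H2O (5 mol %), toluene, 50 °C
Reagents that add atoms: none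
Why: Acid-catalysed E1 dehydration: the hydroxyl group leaves readily as a benzylic cation stabilized by three methoxy groups, and loss of the α-hydrogen gives the conjugated enone, expected mainly as the (E)-isomer with ring B trans to the acyl group; any (Z)-isomer should also be usable in step 6.

Step 6
Reactants: 6 3,5-dimethoxy-2-(trimethylsilyl)phenyl trifluoromethanesulfonate; 11 (E)-2-isopropyl-5-methyl-1-(2,4,6-trimethoxyphenyl)hex-1-en-3-one
Product: 15 rac-4-isobutyl-3-isopropyl-5,7-dimethoxy-2-(2,4,6-trimethoxyphenyl)-2H-chromene, via 3,5-dimethoxybenzyne 12 (not isolated), via benzoxete 13 (not isolated), via ortho-quinone methide 14 (not isolated)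
Conditions: CsF (3 equiv), MeCN–toluene (1:3), 50 °C; 6 (1.5 equiv) added over 8 h
Reagents that add atoms: none
Why: Proposed new method: fluoride removes the trimethylsilyl group of 6 with loss of triflate to give aryne 12, whose triple bond is polarized by the adjacent methoxy group, so the carbonyl oxygen of 11 attacks the aryne carbon remote from that group (future C8a) and the resulting aryl anion, stabilized inductively beside the methoxy group, closes on the carbonyl carbon (future C4) in a stepwise [2+2] addition to benzoxete 13. The strained oxete opens by 4π electrocyclic cleavage of its O–C(sp3) bond to ortho-quinone methide 14, a 1-oxatriene O1=C8a–C4a=C4–C3=C2, and this closes the pyran ring by thermal oxa-6π electrocyclization at O1–C2, which restores the aromaticity of ring A. The closest known reaction type is the [2+2] addition of arynes to the C=O bond of formamides and of α,β-unsaturated aldehydes, the latter ending in the same oxa-6π closure to 2H-chromenes; an enolizable ketone has not been used in this way. C2 is the only stereocentre formed and, with no chiral element present, it forms racemic. The step needs regioselective aryne capture (oxygen to C8a, carbon to C4a), which the methoxy group beside the triple bond secures. It also needs the C=O bond to react in preference to the α-CH2 group and the C=C bond; this is helped by donation from ring B into the carbonyl oxygen, by the trisubstituted alkene shielded by its aryl group, and by slow release of the aryne from sparingly soluble CsF in a weakly polar medium, so that little enolate is present. Either geometry of the exocyclic C4a=C4 bond of 14 can reach the reactive one through reclosure to 13, and the (E)-alkene of 11 places hydrogen, not ring B, inside the closing termini.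

Step 7
Reactants: 15 rac-4-isobutyl-3-isopropyl-5,7-dimethoxy-2-(2,4,6-trimethoxyphenyl)-2H-chromene
Product: 16 (2S,3R,4S)-4-isobutyl-3-isopropyl-5,7-dimethoxy-2-(2,4,6-trimethoxyphenyl)chroman (all-cis)
Conditions: H2 (50 bar), [Ir(cod)(L)][B(3,5-(CF3)2C6H3)4] (2 mol %), L = (S)-2-[2-(dicyclohexylphosphanyl)phenyl]-4-isopropyl-4,5-dihydrooxazole, CH2Cl2, 25 °C, stopped near half conversion; unreacted (R)-15 recovered
Reagents that add atoms: none
Why: Iridium-catalysed asymmetric hydrogenation of a tetrasubstituted aryl alkene with a phosphanyl-oxazoline complex, run as a kinetic resolution: syn delivery of both hydrogens makes isopropyl and isobutyl cis, and the C2 aryl group shields its own face so that addition occurs anti to it. The chiral catalyst should accept the open face of (S)-15 far more readily than that of (R)-15, so near half conversion 16 should form with C3 (R) and C4 (S), while (R)-15 remains and can be returned to the racemate by reversible O1–C2 ionization with catalytic acid. Any C2 epimer formed by addition syn to the aryl group has the same C3 and C4 configuration and converges in step 8.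

Step 8
Reactants: 16 (2S,3R,4S)-4-isobutyl-3-isopropyl-5,7-dimethoxy-2-(2,4,6-trimethoxyphenyl)chroman
Product: 17 (2R,3R,4S)-4-isobutyl-3-isopropyl-5,7-dimethoxy-2-(2,4,6-trimethoxyphenyl)chroman
Conditions: CF3CO2H (5 equiv), CH2Cl2 (dilute), 0 °C to rt; aq NaHCO3
Reagents that add atoms: none
Why: Acid-promoted epimerization: heterolysis of O1–C2 gives a benzylic cation stabilized by the three methoxy groups of ring B (the same stabilization that makes trimethoxybenzyl groups acid-labile), and reclosure by the ring A phenol is reversible. C2 should therefore settle trans to the C3 isopropyl group, with ring B and isopropyl equatorial and isobutyl pseudoaxial away from the C5 methoxy group, whereas the all-cis isomer suffers a 1,3-diaxial contact between ring B and isobutyl; C3 and C4 are not involved.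

Step 9
Reactants: 17 (2R,3R,4S)-4-isobutyl-3-isopropyl-5,7-dimethoxy-2-(2,4,6-trimethoxyphenyl)chroman
Product: 18 (2R,3R,4S)-2-(3,5-diformyl-2,4,6-trimethoxyphenyl)-4-isobutyl-3-isopropyl-5,7-dimethoxychroman-6,8-dicarbaldehyde
Conditions: Cl2CHOMe (12 equiv), TiCl4 (12 equiv), CH2Cl2, −20 °C to rt; ice-water
Reagents that add atoms: dichloromethyl methyl ether, COC(Cl)Cl; water, O
Why: Rieche formylation (electrophilic substitution by the chloro(methoxy)methyl cation, hydrolysed to the aldehyde on work-up): the four remaining aryl C–H positions C6, C8, C3' and C5' each lie between two oxygen substituents and are the only ones open, so exhaustive formylation has no regiochemical choice. Titanium-assisted loss of a methyl group next to a new formyl group is harmless, since such congeners converge in step 10.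

Step 10
Reactants: 18 (2R,3R,4S)-2-(3,5-diformyl-2,4,6-trimethoxyphenyl)-4-isobutyl-3-isopropyl-5,7-dimethoxychroman-6,8-dicarbaldehyde
Product: 19 sideroxylonal A, (2R,3R,4S)-2-(3,5-diformyl-2,4,6-trihydroxyphenyl)-5,7-dihydroxy-4-isobutyl-3-isopropylchroman-6,8-dicarbaldehyde
Conditions: BBr3 (10 equiv), CH2Cl2, −78 °C to rt; H2O
Reagents that add atoms: none
Why: Lewis-acid cleavage of aryl methyl ethers: every methoxy group of 18 is ortho to a formyl group, so BBr3 chelates and all five should be cleaved by bromide attack on the methyl group. The formyl-deactivated ring B no longer supports ionization of O1–C2, and C2 already has its thermodynamic configuration.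

**Compound list**

1 | 3,5-dimethoxyphenol | COc1cc(O)cc(OC)c1 | starting material
2 | 2-bromo-3,5-dimethoxyphenol | COc1cc(O)c(Br)c(OC)c1 | intermediate
3 | (2-bromo-3,5-dimethoxyphenoxy)trimethylsilane | COc1cc(O[Si](C)(C)C)c(Br)c(OC)c1 | intermediate
4 | [2,4-dimethoxy-6-(trimethylsilyloxy)phenyl]lithium | COc1cc(O[Si](C)(C)C)c([Li])c(OC)c1 | intermediate (not isolated)
5 | lithium 3,5-dimethoxy-2-(trimethylsilyl)phenoxide | COc1cc(O[Li])c([Si](C)(C)C)c(OC)c1 | intermediate (not isolated)
6 | 3,5-dimethoxy-2-(trimethylsilyl)phenyl trifluoromethanesulfonate | COc1cc(OC)c([Si](C)(C)C)c(OS(=O)(=O)C(F)(F)F)c1 | intermediate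
7 | 2,6-dimethylheptan-4-one | CC(C)CC(=O)CC(C)C | starting material
8 | 2,4,6-trimethoxybenzaldehyde | COc1cc(OC)c(C=O)c(OC)c1 | starting material
9 | lithium 2,6-dimethylhept-3-en-4-olate | CC(C)CC(O[Li])=CC(C)C | intermediate (not isolated)
10 | 1-hydroxy-2-isopropyl-5-methyl-1-(2,4,6-trimethoxyphenyl)hexan-3-one, racemic mixture of diastereomers | CC(C)CC(=O)C(C(C)C)C(O)c1c(OC)cc(OC)cc1OC | intermediate
11 | (E)-2-isopropyl-5-methyl-1-(2,4,6-trimethoxyphenyl)hex-1-en-3-one | CC(C)CC(=O)/C(C(C)C)=C/c1c(OC)cc(OC)cc1OC | intermediate
12 | 3,5-dimethoxybenzyne (1,2-didehydro-3,5-dimethoxybenzene) | COC1=CC(OC)=CC#C1 | intermediate (not isolated)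
13 | 2-isobutyl-3,5-dimethoxy-2-[(E)-3-methyl-1-(2,4,6-trimethoxyphenyl)but-1-en-2-yl]-2H-benzo[b]oxete, racemic | CC(C)CC1(/C(C(C)C)=C/c2c(OC)cc(OC)cc2OC)Oc2cc(OC)cc(OC)c21 | intermediate (not isolated)
14 | 6-[(1E)-2-isopropyl-5-methyl-1-(2,4,6-trimethoxyphenyl)hex-1-en-3-ylidene]-3,5-dimethoxycyclohexa-2,4-dien-1-one (ortho-quinone methide, exocyclic geometry not fixed) | O=C1C=C(OC)C=C(OC)C1=C(CC(C)C)/C(C(C)C)=C/c1c(OC)cc(OC)cc1OC | intermediate (not isolated)
15 | 4-isobutyl-3-isopropyl-5,7-dimethoxy-2-(2,4,6-trimethoxyphenyl)-2H-chromene, racemic at C2 | CC(C)CC1=C(C(C)C)C(c2c(OC)cc(OC)cc2OC)Oc2cc(OC)cc(OC)c12 | intermediate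
16 | (2S,3R,4S)-4-isobutyl-3-isopropyl-5,7-dimethoxy-2-(2,4,6-trimethoxyphenyl)chroman | CC(C)C[C@@H]1c2c(OC)cc(OC)cc2O[C@H](c2c(OC)cc(OC)cc2OC)[C@@H]1C(C)C | intermediate
17 | (2R,3R,4S)-4-isobutyl-3-isopropyl-5,7-dimethoxy-2-(2,4,6-trimethoxyphenyl)chroman | CC(C)C[C@@H]1c2c(OC)cc(OC)cc2O[C@@H](c2c(OC)cc(OC)cc2OC)[C@@H]1C(C)C | intermediate
18 | (2R,3R,4S)-2-(3,5-diformyl-2,4,6-trimethoxyphenyl)-4-isobutyl-3-isopropyl-5,7-dimethoxychroman-6,8-dicarbaldehyde | CC(C)C[C@@H]1c2c(OC)c(C=O)c(OC)c(C=O)c2O[C@@H](c2c(OC)c(C=O)c(OC)c(C=O)c2OC)[C@@H]1C(C)C | intermediate
19 | sideroxylonal A, (2R,3R,4S)-2-(3,5-diformyl-2,4,6-trihydroxyphenyl)-5,7-dihydroxy-4-isobutyl-3-isopropylchroman-6,8-dicarbaldehyde | CC(C)C[C@@H]1c2c(O)c(C=O)c(O)c(C=O)c2O[C@@H](c2c(O)c(C=O)c(O)c(C=O)c2O)[C@@H]1C(C)C | target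

**Step count and risk**

Total step count: 10. Longest linear sequence: 8 steps (steps 1, 2, 3, 6, 7, 8, 9, 10); the enone branch (steps 4 and 5) joins at step 6.

Steps least certain to work:

Step 6 (key step, proposed new method). The most likely failure is proton transfer from the α-CH2 group of the ketone, either to the aryl anion of the zwitterion before it closes to the oxete or to fluoride, which leads to net ene reaction or α-arylation of the enolate instead of [2+2] addition. Further risks are closure of the aryl anion onto the β-carbon (a formal [4+2] addition that would give the isomeric 4H-chromene), a 1,5-hydrogen shift within the quinone methide from the isobutyl CH2 to oxygen, and capture of the quinone methide by a second aryne. The fallback uses known chemistry and forms the same C4a–C4 and O1–C2 bonds from a ring A piece that already carries O1. It sets out from 2 and 11 and returns at 15. Phenol 2 is protected with MOMCl and i-Pr2NEt in CH2Cl2 to give 2-bromo-1,5-dimethoxy-3-(methoxymethoxy)benzene F1. Bromine–lithium exchange (n-BuLi, THF, −78 °C) gives the aryllithium F2, which, used together with anhydrous CeCl3 to suppress enolization of the hindered ketone, adds 1,2 to the carbonyl group of 11 to give the tertiary allylic alcohol F3. Aqueous HCl in THF then removes the MOM group and ionizes the tertiary alcohol to an allyl cation delocalized onto C2 (equivalently, dehydrates it to quinone methide 14), and the phenol closes at C2 to give 15. Addition of aryllithium reagents to enones and acid-mediated cyclization of 2-(1-hydroxyallyl)phenols to 2H-chromenes are both established.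

Step 7. The alkene is tetrasubstituted and flanked by isopropyl, isobutyl, the C5 methoxy group and the C2 aryl group, so the catalyst may fail to turn over. The second risk is insufficient discrimination between the enantiomers of 15: reduction of (R)-15 under substrate control would erode the enantiomeric purity that step 8 cannot restore. Opening of the chromene by the acidic iridium hydride is a third possibility. The fallback separates the two sources of control. It sets out from 15 and returns at 16. Racemic 15 is resolved by preparative chromatography on a chiral stationary phase into (S)-4-isobutyl-3-isopropyl-5,7-dimethoxy-2-(2,4,6-trimethoxyphenyl)-2H-chromene F4 and its (R)-enantiomer F5, the latter being racemized with catalytic acid and recycled. F4 is then hydrogenated with the achiral, highly active complex [Ir(cod)(PCy3)(py)][B(3,5-(CF3)2C6H3)4] under H2 (50 bar, CH2Cl2); addition anti to the C2 aryl group gives 16 by substrate control alone.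

Step 9. Each formyl group deactivates its ring, so the reaction may stall at a di- or triformyl stage; the Lewis acid may also ionize O1–C2 before ring B is deactivated, with Friedel–Crafts capture of the cation by another electron-rich arene. The fallback reverses the order of the last two operations and also removes the need for step 10. It sets out from 17 and returns at 19. BBr3 in CH2Cl2 converts 17 into the pentaphenol F6, (2R,3R,4S)-2-(2,4,6-trihydroxyphenyl)-4-isobutyl-3-isopropylchroman-5,7-diol, handled under argon. The free phloroglucinol rings, far more nucleophilic than their ethers, are then formylated four times by the Vilsmeier–Haack reaction (POCl3, DMF, then aqueous hydrolysis), a known way to diformylphloroglucinols, giving 19 directly.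

Step 8. The benzylic cation may lose the C3 hydrogen (E1) and be reprotonated, which would scramble C3; at higher concentration it may alkylate a second molecule. The fallback moves the epimerization to the end and changes its mechanism from a carbocation to a quinone methide. It sets out from 16 and returns at 19. Compound 16 is formylated as in step 9 to the all-cis tetra-aldehyde F7 and demethylated as in step 10 to 2-epi-sideroxylonal A F8. Mild base (NaHCO3, MeOH, 40 °C, argon) then lets a ring B phenoxide expel the ring A phenoxide, a good leaving group because of its two formyl groups, and the quinone methide so formed recloses by oxa-Michael addition to the more stable epimer 19. This is the known mode of C2 epimerization of flavan-type polyphenols; if the Lewis acid of the formylation has already equilibrated C2, the sequence simply rejoins at 18.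

Step 1. Bromination may go para to the hydroxyl group (C4, between the two methoxy groups) or twice, and separation may be laborious. The fallback replaces electrophilic substitution by directed ortho-metalation, whose regiochemistry is fixed by the stronger directing group. It sets out from 1 and returns at 6. Phenol 1 is converted with isopropyl isocyanate and Et3N into the carbamate F9. Ortho-lithiation between carbamate and methoxy (n-BuLi, TMEDA, THF, −78 °C, with the N–H masked in situ by silylation) and quenching with Me3SiCl give the silyl carbamate F10. Cleavage with Et2NH and DBU in MeCN gives 3,5-dimethoxy-2-(trimethylsilyl)phenol F11, and triflation (Tf2O, pyridine) gives 6.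

**Further compounds**

F1 | step 6 | 2-bromo-1,5-dimethoxy-3-(methoxymethoxy)benzene | COCOc1cc(OC)cc(OC)c1Br
F2 | step 6 | [2,4-dimethoxy-6-(methoxymethoxy)phenyl]lithium | COCOc1cc(OC)cc(OC)c1[Li]
F3 | step 6 | (E)-3-[2,4-dimethoxy-6-(methoxymethoxy)phenyl]-2-isopropyl-5-methyl-1-(2,4,6-trimethoxyphenyl)hex-1-en-3-ol, racemic | CC(C)CC(O)(c1c(OCOC)cc(OC)cc1OC)/C(C(C)C)=C/c1c(OC)cc(OC)cc1OC
F4 | step 7 | (S)-4-isobutyl-3-isopropyl-5,7-dimethoxy-2-(2,4,6-trimethoxyphenyl)-2H-chromene | CC(C)CC1=C(C(C)C)[C@@H](c2c(OC)cc(OC)cc2OC)Oc2cc(OC)cc(OC)c12
F5 | step 7 | (R)-4-isobutyl-3-isopropyl-5,7-dimethoxy-2-(2,4,6-trimethoxyphenyl)-2H-chromene | CC(C)CC1=C(C(C)C)[C@H](c2c(OC)cc(OC)cc2OC)Oc2cc(OC)cc(OC)c12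
F6 | step 9 | (2R,3R,4S)-2-(2,4,6-trihydroxyphenyl)-4-isobutyl-3-isopropylchroman-5,7-diol | CC(C)C[C@@H]1c2c(O)cc(O)cc2O[C@@H](c2c(O)cc(O)cc2O)[C@@H]1C(C)C
F7 | step 8 | (2S,3R,4S)-2-(3,5-diformyl-2,4,6-trimethoxyphenyl)-4-isobutyl-3-isopropyl-5,7-dimethoxychroman-6,8-dicarbaldehyde | CC(C)C[C@@H]1c2c(OC)c(C=O)c(OC)c(C=O)c2O[C@H](c2c(OC)c(C=O)c(OC)c(C=O)c2OC)[C@@H]1C(C)C
F8 | step 8 | 2-epi-sideroxylonal A, (2S,3R,4S)-2-(3,5-diformyl-2,4,6-trihydroxyphenyl)-5,7-dihydroxy-4-isobutyl-3-isopropylchroman-6,8-dicarbaldehyde | CC(C)C[C@@H]1c2c(O)c(C=O)c(O)c(C=O)c2O[C@H](c2c(O)c(C=O)c(O)c(C=O)c2O)[C@@H]1C(C)C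
F9 | step 1 | 3,5-dimethoxyphenyl N-isopropylcarbamate | COc1cc(OC)cc(OC(=O)NC(C)C)c1
F10 | step 1 | 3,5-dimethoxy-2-(trimethylsilyl)phenyl N-isopropylcarbamate | COc1cc(OC)c([Si](C)(C)C)c(OC(=O)NC(C)C)c1
F11 | step 1 | 3,5-dimethoxy-2-(trimethylsilyl)phenol | COc1cc(O)c([Si](C)(C)C)c(OC)c1
A1 | alternative 1 | 4,4,5,5-tetramethyl-2-(2,4,6-trimethoxyphenyl)-1,3,2-dioxaborolane | COc1cc(OC)c(B2OC(C)(C)C(C)(C)O2)c(OC)c1
A2 | alternative 1 | 3-methylbutyl N,N-diisopropylcarbamate | CC(C)CCOC(=O)N(C(C)C)C(C)C
A3 | alternative 1 | 2-methylpropyl 2,4,6-triisopropylbenzoate | CC(C)COC(=O)c1c(C(C)C)cc(C(C)C)cc1C(C)C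
A4 | alternative 1 | 2-[(3R,4S)-2,6-dimethyl-4-(2,4,6-trimethoxyphenyl)heptan-3-yl]-4,4,5,5-tetramethyl-1,3,2-dioxaborolane | CC(C)C[C@H](c1c(OC)cc(OC)cc1OC)[C@@H](C(C)C)B1OC(C)(C)C(C)(C)O1
A5 | alternative 2 | dimethyl 6-alkoxy-4-methoxy-2-oxo-2H-pyran-3,5-dicarboxylate whose alkoxy group is the C2–C3–C4 chain with 3,5-bis(methoxycarbonyl)-2,4,6-trimethoxyphenyl on C2, isopropyl on C3, and isobutyl and (triisopropylsilyloxy)ethynyl on C4, configured as in the target | CC(C)C[C@H](C#CO[Si](C(C)C)(C(C)C)C(C)C)[C@@H](C(C)C)[C@H](c1c(OC)c(C(=O)OC)c(OC)c(C(=O)OC)c1OC)OC1=C(C(=O)OC)C(OC)=C(C(=O)OC)C(=O)O1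
A6 | alternative 2 | dimethyl (2R,3R,4S)-2-[3,5-bis(methoxycarbonyl)-2,4,6-trimethoxyphenyl]-4-isobutyl-3-isopropyl-7-methoxy-5-(triisopropylsilyloxy)chroman-6,8-dicarboxylate | CC(C)C[C@@H]1c2c(O[Si](C(C)C)(C(C)C)C(C)C)c(C(=O)OC)c(OC)c(C(=O)OC)c2O[C@@H](c2c(OC)c(C(=O)OC)c(OC)c(C(=O)OC)c2OC)[C@@H]1C(C)C
A7 | alternative 3 | 2-[(2R,3S)-2-isopropyl-5-methyl-3-(2,4,6-trihydroxyphenyl)hexyl]benzene-1,3,5-triol | CC(C)C[C@H](c1c(O)cc(O)cc1O)[C@@H](C(C)C)Cc1c(O)cc(O)cc1O
A8 | alternative 3 | (2R,3R,4S)-2-(2,4,6-trihydroxyphenyl)-4-isobutyl-3-isopropylchroman-5,7-diol (tetra-deformyl sideroxylonal A) | CC(C)C[C@@H]1c2c(O)cc(O)cc2O[C@@H](c2c(O)cc(O)cc2O)[C@@H]1C(C)C
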